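Ring C is cut at O1–C2 and C4–C4a, giving a symmetric ring A donor and a C6–C3 glycidic amide that already carries ring B and the C3 oxygen. In one flask, 2-lithio-1,3,5-tris(methoxymethoxy)benzene acylates the (2R,3S)-oxirane morpholine amide (C4–C4a); acid then opens the oxirane at benzylic C2 with an ortho oxygen of ring A (O1–C2) and removes all MOM groups, giving the target. The step exploits the threefold symmetry of phloroglucinol ring A, whose C–H carbons each lie between two equivalent oxygens, and the 2′,4′-dioxygenated ring B, which activates C2; C3 is set beforehand by catalytic asymmetric epoxidation.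

Key step: step 7

Remark: diethyl (2-morpholino-2-oxoethyl)phosphonate 7 is taken as purchasable, like 1, 2, 5 and 10.
Remark: the (S)-BINOL samarium catalyst is assumed to give the (2R,3S)-oxirane; should the sense of induction be the opposite, (R)-BINOL is used instead.

Step 1
Reactants: 1 5-bromo-2,4-dihydroxybenzaldehyde; 2 geranyl bromide, (2E)-1-bromo-3,7-dimethylocta-2,6-diene
Product: 3 5-bromo-3-[(2E)-3,7-dimethylocta-2,6-dien-1-yl]-2,4-dihydroxybenzaldehyde
Conditions: KOH (10% aq), 2 added slowly, 0 °C → rt
Reagents that add atoms: none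
Why: Phenoxide C-alkylation: in water the resorcinol dianion of 1 should be alkylated by the primary allylic bromide at C3, the only free carbon ortho or para to both oxygens (C5 carries Br), by SN2 so that the E-alkene is kept.

Step 2
Reactants: 3 5-bromo-3-geranyl-2,4-dihydroxybenzaldehyde
Product: 4 5-bromo-3-[(2E)-3,7-dimethylocta-2,6-dien-1-yl]-2,4-bis(methoxymethoxy)benzaldehyde
Conditions: NaH, MOMCl, DMF, 0 °C → rt
Reagents that add atoms: chloromethyl methyl ether (MOMCl), COCCl
Why: Williamson-type O-alkylation of both sodium phenoxides gives the bis-acetal, which masks the phenols through the basic and organometallic steps and is cleaved in the acid stage of step 7.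

Step 3
Reactants: 4 5-bromo-3-geranyl-2,4-bis(methoxymethoxy)benzaldehyde; 5 4,4,5,5-tetramethyl-2-(3-methylbut-2-en-1-yl)-1,3,2-dioxaborolane (prenylboronic acid pinacol ester)
Product: 6 3-[(2E)-3,7-dimethylocta-2,6-dien-1-yl]-2,4-bis(methoxymethoxy)-5-(3-methylbut-2-en-1-yl)benzaldehyde
Conditions: Pd(dppf)Cl2 (5 mol %), CsF, THF, 65 °C
Reagents that add atoms: none
Why: Suzuki–Miyaura coupling of the aryl bromide with the allylic boronate; reductive elimination at the unsubstituted allyl terminus should give the linear 3-methylbut-2-enyl group, and the aldehyde, MOM ethers and trisubstituted alkenes are inert.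

Step 4
Reactants: 6 3-geranyl-2,4-bis(methoxymethoxy)-5-prenylbenzaldehyde; 7 diethyl (2-morpholino-2-oxoethyl)phosphonate
Product: 8 (2E)-3-{3-[(2E)-3,7-dimethylocta-2,6-dien-1-yl]-2,4-bis(methoxymethoxy)-5-(3-methylbut-2-en-1-yl)phenyl}-1-(morpholin-4-yl)prop-2-en-1-one
Conditions: NaH, THF, 0 °C → rt
Reagents that add atoms: none
Why: Horner–Wadsworth–Emmons olefination with the amide-stabilised phosphonate anion should give the E-enamide under thermodynamic control.

Step 5
Reactants: 8 (E)-cinnamoyl morpholine amide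
Product: 9 {(2R,3S)-3-[3-geranyl-2,4-bis(methoxymethoxy)-5-prenylphenyl]oxiran-2-yl}(morpholin-4-yl)methanone
Conditions: Sm(O-i-Pr)3/(S)-BINOL/Ph3As=O (1:1:1, 10 mol %), t-BuOOH (decane), MS 4 Å, THF, rt
Reagents that add atoms: tert-butyl hydroperoxide, CC(C)(C)OO
Why: Samarium–BINOL-catalysed nucleophilic (Weitz–Scheffer-type) asymmetric epoxidation: the samarium-bound tert-butyl peroxide adds to the β-carbon of the coordinated enamide from the face set by the (S)-BINOL ligand and closes to the trans-oxirane, which should set both centres as 2R,3S, while the electron-rich geranyl and prenyl alkenes do not react with the nucleophilic oxidant.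

Step 6
Reactants: 10 phloroglucinol (benzene-1,3,5-triol)
Product: 11 1,3,5-tris(methoxymethoxy)benzene
Conditions: NaH, MOMCl, DMF, 0 °C → rt
Reagents that add atoms: chloromethyl methyl ether (MOMCl), COCCl
Why: Threefold Williamson-type O-alkylation gives the tris-acetal, whose OMOM groups direct the lithiation of step 7 and are lost in its acid stage.

Step 7
Reactants: 11 1,3,5-tris(methoxymethoxy)benzene; 9 (2R,3S)-oxirane morpholine amide
Product: 16 (2R,3R)-2-{3-[(2E)-3,7-dimethylocta-2,6-dien-1-yl]-2,4-dihydroxy-5-(3-methylbut-2-en-1-yl)phenyl}-3,5,7-trihydroxy-2,3-dihydro-4H-chromen-4-one, via aryllithium 12 (not isolated), via lithium hemiaminal alkoxide 13 (not isolated), via epoxy ketone 14 (not isolated), via tetra-MOM dihydroflavonol 15 (not isolated)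
Conditions: 11, n-BuLi (1.05 equiv each), THF, 0 °C, 1 h; then 9, −78 → −20 °C; then MeOH, conc. HCl, 0 → 45 °C, same flask
Reagents that add atoms: none
Why: Directed ortho-lithiation of 11 at a carbon flanked by two OMOM groups gives 12, which adds to the amide carbonyl of 9 to give the stable tetrahedral alkoxide 13 (C4–C4a bond) without touching the oxirane; acid then collapses 13 to epoxy ketone 14, protonates the oxirane and opens it at the benzylic carbon, where an ortho oxygen of ring A closes the O1–C2 bond with loss of its MOM group (15), before the remaining four MOM acetals are methanolysed to 16. The closest known reaction types are the acylation of aryllithiums by morpholine or Weinreb amides and the HCl/MeOH deprotection–cyclisation of 2′-OMOM chalcone epoxides to trans-dihydroflavonols. Ring C closes by a 6-endo-tet opening of the oxirane, favoured over 5-exo attack at C3 because C2 is benzylic and stabilised by the 2′,4′-dioxygenated ring B. C3 keeps the R configuration from step 5 because its C–O bond is never broken; C2 should arise R by inversion at the (S)-oxirane carbon, and any ionised material is funnelled under the reversible acid conditions to the same 2,3-trans isomer with aryl and OH both equatorial, so C3 controls C2. The step needs C-acylation before any activation of the oxirane (secured by the carbon–lithium bond and the low temperature), O-attack instead of C-attack at C2 (secured by the deactivating ketone on ring A and by intramolecularity) and no regiochemical choice on ring A (secured by its threefold symmetry, since both flanking oxygens are equivalent).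

Compound list
1 | 5-bromo-2,4-dihydroxybenzaldehyde | O=Cc1cc(Br)c(O)cc1O | starting material
2 | geranyl bromide, (2E)-1-bromo-3,7-dimethylocta-2,6-diene | CC(C)=CCC/C(C)=C/CBr | starting material
3 | 5-bromo-3-[(2E)-3,7-dimethylocta-2,6-dien-1-yl]-2,4-dihydroxybenzaldehyde | CC(C)=CCC/C(C)=C/Cc1c(O)c(Br)cc(C=O)c1O | intermediate
4 | 5-bromo-3-[(2E)-3,7-dimethylocta-2,6-dien-1-yl]-2,4-bis(methoxymethoxy)benzaldehyde | CC(C)=CCC/C(C)=C/Cc1c(OCOC)c(Br)cc(C=O)c1OCOC | intermediate
5 | 4,4,5,5-tetramethyl-2-(3-methylbut-2-en-1-yl)-1,3,2-dioxaborolane | CC(C)=CCB1OC(C)(C)C(C)(C)O1 | starting material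
6 | 3-[(2E)-3,7-dimethylocta-2,6-dien-1-yl]-2,4-bis(methoxymethoxy)-5-(3-methylbut-2-en-1-yl)benzaldehyde | CC(C)=CCC/C(C)=C/Cc1c(OCOC)c(CC=C(C)C)cc(C=O)c1OCOC | intermediate
7 | diethyl (2-morpholino-2-oxoethyl)phosphonate | CCOP(=O)(OCC)CC(=O)N1CCOCC1 | starting material
8 | (2E)-3-{3-[(2E)-3,7-dimethylocta-2,6-dien-1-yl]-2,4-bis(methoxymethoxy)-5-(3-methylbut-2-en-1-yl)phenyl}-1-(morpholin-4-yl)prop-2-en-1-one | CC(C)=CCC/C(C)=C/Cc1c(OCOC)c(CC=C(C)C)cc(/C=C/C(=O)N2CCOCC2)c1OCOC | intermediate
9 | {(2R,3S)-3-[3-geranyl-2,4-bis(methoxymethoxy)-5-prenylphenyl]oxiran-2-yl}(morpholin-4-yl)methanone | CC(C)=CCC/C(C)=C/Cc1c(OCOC)c(CC=C(C)C)cc([C@@H]2O[C@H]2C(=O)N2CCOCC2)c1OCOC | intermediate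
10 | phloroglucinol (benzene-1,3,5-triol) | Oc1cc(O)cc(O)c1 | starting material
11 | 1,3,5-tris(methoxymethoxy)benzene | COCOc1cc(OCOC)cc(OCOC)c1 | intermediate
12 | 2,4,6-tris(methoxymethoxy)phenyllithium | [Li]c1c(OCOC)cc(OCOC)cc1OCOC | intermediate
13 | lithium alkoxide of the morpholine hemiaminal from 12 and 9 (oxirane 2R,3S; carbinol carbon unassigned) | CC(C)=CCC/C(C)=C/Cc1c(OCOC)c(CC=C(C)C)cc([C@@H]2O[C@H]2C(O[Li])(N2CCOCC2)c2c(OCOC)cc(OCOC)cc2OCOC)c1OCOC | intermediate
14 | {(2R,3S)-3-[3-geranyl-2,4-bis(methoxymethoxy)-5-prenylphenyl]oxiran-2-yl}[2,4,6-tris(methoxymethoxy)phenyl]methanone | CC(C)=CCC/C(C)=C/Cc1c(OCOC)c(CC=C(C)C)cc([C@@H]2O[C@H]2C(=O)c2c(OCOC)cc(OCOC)cc2OCOC)c1OCOC | intermediate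
15 | (2R,3R)-2-[3-geranyl-2,4-bis(methoxymethoxy)-5-prenylphenyl]-3-hydroxy-5,7-bis(methoxymethoxy)-2,3-dihydro-4H-chromen-4-one | CC(C)=CCC/C(C)=C/Cc1c(OCOC)c(CC=C(C)C)cc([C@H]2Oc3cc(OCOC)cc(OCOC)c3C(=O)[C@@H]2O)c1OCOC | intermediate
16 | (2R,3R)-2-{3-[(2E)-3,7-dimethylocta-2,6-dien-1-yl]-2,4-dihydroxy-5-(3-methylbut-2-en-1-yl)phenyl}-3,5,7-trihydroxy-2,3-dihydro-4H-chromen-4-one (CNP0174333.1) | CC(C)=CCC/C(C)=C/Cc1c(O)c(CC=C(C)C)cc([C@H]2Oc3cc(O)cc(O)c3C(=O)[C@@H]2O)c1O | target

Total step count: 7
Longest linear sequence: 6 (steps 1 to 5, then step 7)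

Steps most likely to fail

1. Step 7. Two processes may defeat it. In the first stage the hindered aryllithium may abstract the oxirane C–H next to the amide, or attack the oxirane, instead of adding to the carbonyl. In the acid stage, ionisation at C2 may leak into a 1,2-acyl shift or solvolysis, or the freed ortho-prenyl and ortho-geranyl phenols may close to chromans before ring C closes cleanly. The fallback replaces the oxirane by a dioxolane and still joins the two halves in one flask. It sets out from 9: acetone with Bi(OTf)3 (cat.) at rt should convert the oxirane into the acetonide [(4R)-5-(3-geranyl-2,4-bis(methoxymethoxy)-5-prenylphenyl)-2,2-dimethyl-1,3-dioxolan-4-yl](morpholin-4-yl)methanone F1. The C–O bond at the amide-bearing carbon is not broken, so that centre stays R; the benzylic centre may be a mixture, which does not matter. F1 is then treated with 12 (from 11 and n-BuLi) in THF at −78 °C and, in the same flask, with HCl/MeOH at 45 °C. The acetonide and MOM groups fall, the benzylic C–O bond ionises under the influence of ring B, and the ortho OH of ring A closes O1–C2 under thermodynamic control to the 2,3-trans isomer. The fallback comes back to the route at 16.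

2. Step 5. Conjugate addition of the samarium peroxide to the electron-rich, ortho-disubstituted cinnamamide may be slow, so that the catalyst ages and enantioselectivity erodes. The fallback changes the acceptor to an activated ester equivalent. It sets out from 6: Horner–Wadsworth–Emmons olefination with diethyl [2-oxo-2-(1H-pyrrol-1-yl)ethyl]phosphonate (NaH, THF) should give the (2E)-3-aryl-1-(1H-pyrrol-1-yl)prop-2-en-1-one F2, a more electrophilic, monodentate acceptor. Sm(O-i-Pr)3/(S)-H8-BINOL/Ph3As=O with t-BuOOH and MS 4 Å in THF should then give the (2R,3S)-epoxy N-acylpyrrole F3. F3 takes the place of 9 in step 7: 12 adds to the acylpyrrole and the pyrrolyl carbinol collapses on acidification. The fallback comes back to the route at 14, inside step 7.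

3. Step 1. O-alkylation and double alkylation may outrun C-alkylation at the hindered C3, so that little C-geranyl phenol forms. The fallback builds ring B by three directed ortho-lithiations instead and replaces steps 1 to 3. It sets out from geranyl bromide 2, with resorcinol as an extra purchased material. Resorcinol is protected (NaH, MOMCl, DMF) as 1,3-bis(methoxymethoxy)benzene F4. Lithiation between the two OMOM groups (n-BuLi, THF, 0 °C), then CuI (cat.) and 2, should give 2-[(2E)-3,7-dimethylocta-2,6-dien-1-yl]-1,3-bis(methoxymethoxy)benzene F5. A second ortho-lithiation (n-BuLi, TMEDA, THF, −20 °C), then CuI (cat.) and prenyl bromide, should give 2-geranyl-1,3-bis(methoxymethoxy)-4-(3-methylbut-2-en-1-yl)benzene F6. A third ortho-lithiation next to the remaining free OMOM position, quenched with DMF, should give the aldehyde. The fallback comes back to the route at 6.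

Further compounds
F1 | step 7 | [(4R)-5-{3-[(2E)-3,7-dimethylocta-2,6-dien-1-yl]-2,4-bis(methoxymethoxy)-5-(3-methylbut-2-en-1-yl)phenyl}-2,2-dimethyl-1,3-dioxolan-4-yl](morpholin-4-yl)methanone (C5 unassigned) | CC(C)=CCC/C(C)=C/Cc1c(OCOC)c(CC=C(C)C)cc(C2OC(C)(C)O[C@H]2C(=O)N2CCOCC2)c1OCOC
F2 | step 5 | (2E)-3-{3-[(2E)-3,7-dimethylocta-2,6-dien-1-yl]-2,4-bis(methoxymethoxy)-5-(3-methylbut-2-en-1-yl)phenyl}-1-(1H-pyrrol-1-yl)prop-2-en-1-one | CC(C)=CCC/C(C)=C/Cc1c(OCOC)c(CC=C(C)C)cc(/C=C/C(=O)n2cccc2)c1OCOC
F3 | step 5 | {(2R,3S)-3-[3-geranyl-2,4-bis(methoxymethoxy)-5-prenylphenyl]oxiran-2-yl}(1H-pyrrol-1-yl)methanone | CC(C)=CCC/C(C)=C/Cc1c(OCOC)c(CC=C(C)C)cc([C@@H]2O[C@H]2C(=O)n2cccc2)c1OCOC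
F4 | step 1 | 1,3-bis(methoxymethoxy)benzene | COCOc1cccc(OCOC)c1
F5 | step 1 | 2-[(2E)-3,7-dimethylocta-2,6-dien-1-yl]-1,3-bis(methoxymethoxy)benzene | CC(C)=CCC/C(C)=C/Cc1c(OCOC)cccc1OCOC
F6 | step 1 | 2-[(2E)-3,7-dimethylocta-2,6-dien-1-yl]-1,3-bis(methoxymethoxy)-4-(3-methylbut-2-en-1-yl)benzene | CC(C)=CCC/C(C)=C/Cc1c(OCOC)c(CC=C(C)C)ccc1OCOC
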